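**Plan**

- Oxolane numbering: O1, C2 (3,4-dihydroxyphenyl), C3 (CH2OH), C4 (OH and 3,4-dimethoxybenzyl), C5 (H2). The enabling feature is C4, a ring carbon carrying an oxygen and an exocyclic CH2–aryl group. This is the 1,2-adduct of an aryl group and an oxygen across an exocyclic C4=CH2 bond, with the C4 oxygen cis to the C3 CH2O arm, so both oxygens fit into one six-membered carbonate ring.
- Retrosynthetic cuts, last bond first: aryl–CH2 and C4–O (one radical–polar step on a 4-methylideneoxolane with a CH2OBoc arm on C3); O1–C5 (Mitsunobu etherification); C2–C3 (allylboration of 3,4-diacetoxybenzaldehyde); the C–CH2B bond of the allylboronate (Negishi coupling of a vinyl iodide from a butynediol monoether).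
- Forward order: the acyclic five-carbon allylboronate is built first and joined to the aldehyde, then the oxolane (ring A) is closed. The cyclic carbonate (ring B) is closed in the key step and opened again in the last step.
- Stereochemistry: C2 and C3 arise together in the allylboration (syn from the fixed alkene geometry of the boronate, absolute sense from the chiral phosphoric acid (R)-TRIP). C4 is set in the key step by the carbonate tether anchored on C3.
- The catechol oxygens travel as acetates. They deactivate the C2 aryl ring toward oxidation and benzylic ionisation, and they are removed in the same methanolysis that opens the carbonate.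

Key step: step 8

Assumption: (R)-TRIP is taken to direct the allyl group to the Re face of 8, as it does for benzaldehyde with allyl and crotyl pinacolboronates; 1, 4, 8 and 13 are taken as catalogue compounds.

**Step 1**
Reactants: 1 4-[(tert-butyldimethylsilyl)oxy]but-2-yn-1-ol
Product: 3 (Z)-4-[(tert-butyldimethylsilyl)oxy]-3-iodobut-2-en-1-ol, via cyclic alkenylalanate 2 (not isolated)
Conditions: NaAlH2(OCH2CH2OMe)2 (1.5 equiv), THF, 0 °C; then I2, THF, −78 to 0 °C
Reagents that add atoms: iodine, SMILES [I][I]
Why: Hydroxyl-directed trans-hydroalumination of a propargylic alcohol puts hydride on the near alkyne carbon and aluminium on the far one inside a five-membered ring, and iodine cleaves the C–Al bond with retention, so iodine should end up cis to the CH2OH group ((Z)-alkene) while the silyl ether survives at 0 °C.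

**Step 2**
Reactants: 3 (Z)-4-[(tert-butyldimethylsilyl)oxy]-3-iodobut-2-en-1-ol; 4 2-(iodomethyl)-4,4,5,5-tetramethyl-1,3,2-dioxaborolane
Product: 6 (E)-4-[(tert-butyldimethylsilyl)oxy]-3-[(4,4,5,5-tetramethyl-1,3,2-dioxaborolan-2-yl)methyl]but-2-en-1-ol, via borylmethylzinc iodide 5 (not isolated)
Conditions: Zn dust, THF, rt (4 to 5); then 3, Pd(OAc)2 (2 mol%), SPhos (4 mol%), THF, rt
Reagents that add atoms: none
Why: Negishi coupling of an alkenyl iodide with a borylmethylzinc iodide keeps the alkene geometry, so the CH2B group takes the place of iodine cis to the CH2OH arm (the geometry of a (Z)-crotylboronate; the descriptor becomes E only through the priority change); the weakly basic zinc reagent should tolerate the free hydroxyl, and the carbonate is not yet present because an allylic carbonate would ionise with zerovalent palladium.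

**Step 3**
Reactants: 6 (E)-4-[(tert-butyldimethylsilyl)oxy]-3-[(4,4,5,5-tetramethyl-1,3,2-dioxaborolan-2-yl)methyl]but-2-en-1-ol
Product: 7 tert-butyl (E)-4-[(tert-butyldimethylsilyl)oxy]-3-[(4,4,5,5-tetramethyl-1,3,2-dioxaborolan-2-yl)methyl]but-2-en-1-yl carbonate
Conditions: Boc2O (1.2 equiv), DMAP (5 mol%), CH2Cl2, 0 °C
Reagents that add atoms: di-tert-butyl dicarbonate, SMILES CC(C)(C)OC(=O)OC(=O)OC(C)(C)C
Why: DMAP-catalysed acylation of the primary allylic alcohol with Boc2O installs the tert-butyl carbonate that later delivers oxygen to C4, and the pinacol allylboronate has nothing to react with under these aprotic conditions.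

**Step 4**
Reactants: 7 tert-butyl (E)-4-[(tert-butyldimethylsilyl)oxy]-3-[(4,4,5,5-tetramethyl-1,3,2-dioxaborolan-2-yl)methyl]but-2-en-1-yl carbonate; 8 3,4-diacetoxybenzaldehyde
Product: 10 tert-butyl (2R)-2-[(R)-(3,4-diacetoxyphenyl)(hydroxy)methyl]-3-{[(tert-butyldimethylsilyl)oxy]methyl}but-3-en-1-yl carbonate, via pinacolboryl ether 9 (not isolated)
Conditions: (R)-TRIP [(R)-3,3'-bis(2,4,6-triisopropylphenyl)-1,1'-binaphthyl-2,2'-diyl hydrogen phosphate] (5 mol%), 4 Å MS, toluene, −30 to 0 °C; then pH 7 phosphate buffer, rt
Reagents that add atoms: none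
Why: Chiral phosphoric acid-catalysed allylboration through a closed chair (Zimmerman–Traxler) transition state: the CH2OBoc group, cis to the CH2B carbon, is forced axial and gives the syn adduct (the later 2,3-cis ring), while the catalyst, bound to a boronate oxygen and the formyl hydrogen, exposes the Re face of 8, so both new stereocentres should form as (R,R).

**Step 5**
Reactants: 10 tert-butyl (2R)-2-[(R)-(3,4-diacetoxyphenyl)(hydroxy)methyl]-3-{[(tert-butyldimethylsilyl)oxy]methyl}but-3-en-1-yl carbonate
Product: 11 tert-butyl (2R)-2-[(R)-(3,4-diacetoxyphenyl)(hydroxy)methyl]-3-(hydroxymethyl)but-3-en-1-yl carbonate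
Conditions: HF·pyridine, pyridine, THF, 0 °C to rt
Reagents that add atoms: none
Why: Silyl ether cleavage with pyridine-buffered HF·pyridine removes the primary allylic silyl group without base, so the neighbouring hydroxy carbonate cannot close to a cyclic carbonate and the aryl acetates and the acetyl-deactivated benzylic alcohol should stay intact.

**Step 6**
Reactants: 11 tert-butyl (2R)-2-[(R)-(3,4-diacetoxyphenyl)(hydroxy)methyl]-3-(hydroxymethyl)but-3-en-1-yl carbonate
Product: 12 tert-butyl [(2R,3R)-2-(3,4-diacetoxyphenyl)-4-methylideneoxolan-3-yl]methyl carbonate (aryl and CH2O arm cis)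
Conditions: PPh3, DIAD, THF, 0 °C to rt
Reagents that add atoms: none
Why: Mitsunobu cyclodehydration of a 1,4-diol: the unhindered primary allylic hydroxyl is activated as its oxyphosphonium salt and displaced by the secondary benzylic hydroxyl (5-exo-tet, ring A), so no bond to C2 or C3 is broken and the cis arrangement from step 4 is carried into the oxolane.

**Step 7**
Reactants: 13 3,4-dimethoxyaniline
Product: 14 3,4-dimethoxybenzenediazonium tetrafluoroborate
Conditions: NaNO2, HBF4 (48% aq), H2O, 0 °C
Reagents that add atoms: sodium nitrite, SMILES [Na+].[O-]N=O; tetrafluoroboric acid, SMILES [H+].F[B-](F)(F)F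
Why: Diazotisation of the arylamine with nitrous acid in aqueous HBF4 precipitates the sparingly soluble diazonium tetrafluoroborate, which is filtered, washed with cold ether and used the same day.

**Step 8**
Reactants: 12 tert-butyl [(2R,3R)-2-(3,4-diacetoxyphenyl)-4-methylideneoxolan-3-yl]methyl carbonate; 14 3,4-dimethoxybenzenediazonium tetrafluoroborate
Product: 15 cis-fused cyclic carbonate (1,3-dioxan-2-one across C3–C4) joining the C3 CH2O oxygen and the C4 oxygen of (2R,3R,4R)-2-(3,4-diacetoxyphenyl)-4-(3,4-dimethoxybenzyl)-3-(hydroxymethyl)oxolan-4-ol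
Conditions: Ru(bpy)3Cl2·6H2O (2 mol%), 14 (2 equiv, in portions), NaHCO3 (2 equiv), degassed MeCN, blue LEDs (455 nm), 20 °C
Reagents that add atoms: none
Why: Proposed new method: excited divalent ruthenium reduces 14 to the 3,4-dimethoxyphenyl radical (loss of N2), this radical adds to the unsubstituted end of the exocyclic C4=CH2 bond of 12 to form the aryl–CH2 bond, and the tertiary C4 radical is oxidised to the cation by trivalent ruthenium or by a second molecule of 14, which closes the photocatalytic cycle or carries a chain. The carbonyl oxygen of the tert-butyl carbonate on the C3 arm captures this cation in a 6-exo closure (ring B, C4–O bond), and the resulting dioxanylium ion sheds isobutene and a proton, taken up by NaHCO3, to leave the 1,3-dioxan-2-one. The closest known reaction types are the photoredox Meerwein carbo-oxygenation of styrenes with arenediazonium salts and the iodocarbonate cyclisation of homoallylic tert-butyl carbonates; what is new is their union on an unactivated 1,1-disubstituted alkene. The quaternary stereocentre C4 is controlled by the tether alone: the three-atom CH2–O–C(=O) link hangs from C3 on one face of the flat cation and can close only there, so the new C4–O bond is cis to the C3 CH2O group and the aryl–CH2 group goes to the opposite face. The step needs regioselectivity (aryl to CH2, oxygen to C4), secured by attack at the unhindered terminus to give the tertiary radical, and chemoselectivity for addition over hydrogen abstraction and for capture over proton loss or Ritter attack by MeCN, secured by MeCN being a poor hydrogen donor, by the intramolecular six-membered delivery of oxygen and by the acetyl-deactivated C2 aryl ring, which resists oxidation, azo coupling and benzylic ionisation.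

**Step 9**
Reactants: 15 cis-fused cyclic carbonate
Product: 16 (3R,4R,5R)-5-(3,4-dihydroxyphenyl)-3-[(3,4-dimethoxyphenyl)methyl]-4-(hydroxymethyl)oxolan-3-ol (the target; 2R,3R,4R in the numbering of the plan)
Conditions: K2CO3 (0.2 equiv), degassed MeOH, argon, 0 °C to rt; then Amberlite IR-120 (H+ form)
Reagents that add atoms: none
Why: Base-catalysed transesterification with methanol (Zemplén-type) cleaves the two aryl acetates as methyl acetate and opens the cyclic carbonate as dimethyl carbonate, freeing the catechol, the C4 tertiary alcohol and the C3 CH2OH without touching any bond to a stereocentre; air is excluded to protect the catecholate.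

**Compound list**

1 | 4-[(tert-butyldimethylsilyl)oxy]but-2-yn-1-ol | OCC#CCO[Si](C)(C)C(C)(C)C | starting material
2 | sodium alkenylalanate, five-membered O–CH2–CH=C(CH2OSi)–Al ring with two 2-methoxyethoxy groups on aluminium | COCCO[Al-]1(OCCOC)OCC=C1CO[Si](C)(C)C(C)(C)C.[Na+] | intermediate
3 | (Z)-4-[(tert-butyldimethylsilyl)oxy]-3-iodobut-2-en-1-ol | OC/C=C(\I)CO[Si](C)(C)C(C)(C)C | intermediate
4 | 2-(iodomethyl)-4,4,5,5-tetramethyl-1,3,2-dioxaborolane | ICB1OC(C)(C)C(C)(C)O1 | starting material
5 | [(4,4,5,5-tetramethyl-1,3,2-dioxaborolan-2-yl)methyl]zinc iodide | I[Zn]CB1OC(C)(C)C(C)(C)O1 | intermediate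
6 | (E)-4-[(tert-butyldimethylsilyl)oxy]-3-[(4,4,5,5-tetramethyl-1,3,2-dioxaborolan-2-yl)methyl]but-2-en-1-ol (CH2B cis to CH2OH) | OC/C=C(\CB1OC(C)(C)C(C)(C)O1)CO[Si](C)(C)C(C)(C)C | intermediate
7 | tert-butyl (E)-4-[(tert-butyldimethylsilyl)oxy]-3-[(4,4,5,5-tetramethyl-1,3,2-dioxaborolan-2-yl)methyl]but-2-en-1-yl carbonate (CH2B cis to CH2OBoc) | CC(C)(C)OC(=O)OC/C=C(\CB1OC(C)(C)C(C)(C)O1)CO[Si](C)(C)C(C)(C)C | intermediate
8 | 3,4-diacetoxybenzaldehyde | CC(=O)Oc1ccc(C=O)cc1OC(C)=O | starting material
9 | O-(pinacolboryl) ether of 10 | C=C(CO[Si](C)(C)C(C)(C)C)[C@H](COC(=O)OC(C)(C)C)[C@@H](OB1OC(C)(C)C(C)(C)O1)c1ccc(OC(C)=O)c(OC(C)=O)c1 | intermediate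
10 | tert-butyl (2R)-2-[(R)-(3,4-diacetoxyphenyl)(hydroxy)methyl]-3-{[(tert-butyldimethylsilyl)oxy]methyl}but-3-en-1-yl carbonate | C=C(CO[Si](C)(C)C(C)(C)C)[C@H](COC(=O)OC(C)(C)C)[C@@H](O)c1ccc(OC(C)=O)c(OC(C)=O)c1 | intermediate
11 | tert-butyl (2R)-2-[(R)-(3,4-diacetoxyphenyl)(hydroxy)methyl]-3-(hydroxymethyl)but-3-en-1-yl carbonate | C=C(CO)[C@H](COC(=O)OC(C)(C)C)[C@@H](O)c1ccc(OC(C)=O)c(OC(C)=O)c1 | intermediate
12 | tert-butyl [(2R,3R)-2-(3,4-diacetoxyphenyl)-4-methylideneoxolan-3-yl]methyl carbonate | C=C1CO[C@@H](c2ccc(OC(C)=O)c(OC(C)=O)c2)[C@H]1COC(=O)OC(C)(C)C | intermediate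
13 | 3,4-dimethoxyaniline | COc1ccc(N)cc1OC | starting material
14 | 3,4-dimethoxybenzenediazonium tetrafluoroborate | COc1ccc([N+]#N)cc1OC.F[B-](F)(F)F | intermediate
15 | cis-fused cyclic carbonate of the C3 CH2OH and C4 OH groups of (2R,3R,4R)-2-(3,4-diacetoxyphenyl)-4-(3,4-dimethoxybenzyl)-3-(hydroxymethyl)oxolan-4-ol | COc1ccc(C[C@]23CO[C@@H](c4ccc(OC(C)=O)c(OC(C)=O)c4)[C@H]2COC(=O)O3)cc1OC | intermediate
16 | (3R,4R,5R)-5-(3,4-dihydroxyphenyl)-3-[(3,4-dimethoxyphenyl)methyl]-4-(hydroxymethyl)oxolan-3-ol | COc1ccc(C[C@]2(O)CO[C@@H](c3ccc(O)c(O)c3)[C@H]2CO)cc1OC | target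

**Step count and risks**

Total step count: 9. Longest linear sequence: 8 steps (steps 1 to 6, 8 and 9); step 7 is a one-step side branch.

Risk 1, step 8. Hydrogen abstraction by the aryl radical and simple reduction of the diazonium salt may outrun addition to the unactivated alkene, or the C4 cation may lose a benzylic proton before the carbonate closes. The fallback sets out from 12 and returns at 15, making the same two bonds one after the other by known reactions. Iodocarbonate cyclisation of 12 with IBr (toluene/CH2Cl2, −80 °C) lets the same tert-butyl carbonate capture the iodonium ion at C4 and should give the cis-fused iodomethyl cyclic carbonate F1. Nickel-catalysed reductive cross-electrophile coupling of this primary iodide with 4-bromo-1,2-dimethoxybenzene (NiI2, 4,4'-di-tert-butyl-2,2'-bipyridine, Zn, NaI, pyridine, DMPU, 60 °C) then forms the aryl–CH2 bond and delivers 15.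

Risk 2, step 4. The hindered trisubstituted boronate may add so slowly that the uncatalysed background reaction erodes facial selectivity, or the acid may promote loss of the allylic carbonate from 7. The fallback sets out from 7 and 8 and returns at 10. The addition is run without acid (toluene, 40 °C), where the closed transition state should still give only the syn adduct, but as a racemate. This is 9 together with its mirror-image boryl ether F2 and, after the buffer work-up, 10 together with the mirror-image alcohol F3. Kinetic resolution by enantioselective acylation (isobutyric anhydride, i-Pr2NEt, the enantiomer of benzotetramisole that acylates (S)-1-arylalkanols faster, CHCl3, 0 °C) turns F3 into the isobutyrate F4, which is removed by chromatography, while unreacted 10 goes on.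

Risk 3, step 2. The free hydroxyl may protonate the zinc reagent, or the alkylzinc with boron on the same carbon may transmetalate too slowly, so that the iodide is reduced or homocoupled. The fallback sets out from 3 and returns at 6. It is a Suzuki–Miyaura coupling of 3 with bis(4,4,5,5-tetramethyl-1,3,2-dioxaborolan-2-yl)methane (Pd[P(t-Bu)3]2, aqueous KOH, 1,4-dioxane, rt). Here a boron-ate complex rather than an organozinc carries the CH2B unit, and only one of the two geminal boryl groups is transferred. No new compound is made on the way.

**Further compounds**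

F1 | step 8 | cis-fused iodomethyl cyclic carbonate (15 with iodine in place of the 3,4-dimethoxyphenyl group) | IC[C@]12CO[C@@H](c3ccc(OC(C)=O)c(OC(C)=O)c3)[C@H]1COC(=O)O2
F2 | step 4 | mirror image of 9, O-(pinacolboryl) ether of F3 | C=C(CO[Si](C)(C)C(C)(C)C)[C@@H](COC(=O)OC(C)(C)C)[C@H](OB1OC(C)(C)C(C)(C)O1)c1ccc(OC(C)=O)c(OC(C)=O)c1
F3 | step 4 | tert-butyl (2S)-2-[(S)-(3,4-diacetoxyphenyl)(hydroxy)methyl]-3-{[(tert-butyldimethylsilyl)oxy]methyl}but-3-en-1-yl carbonate (mirror image of 10) | C=C(CO[Si](C)(C)C(C)(C)C)[C@@H](COC(=O)OC(C)(C)C)[C@H](O)c1ccc(OC(C)=O)c(OC(C)=O)c1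
F4 | step 4 | isobutyrate ester of F3 at the benzylic hydroxyl | C=C(CO[Si](C)(C)C(C)(C)C)[C@@H](COC(=O)OC(C)(C)C)[C@H](OC(=O)C(C)C)c1ccc(OC(C)=O)c(OC(C)=O)c1
F0 | step 2 | none | none
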